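The octamer, carried as its eicosamethyl ether, is cut at the E4–O–F1 ether into an ABCDE phenol and an FGH iodide. The key step builds ring F in one operation by exploiting its vicinal pair of aryl ether carbons F1 and F2 beside the F4–F6 triol and the single F3 hydrogen: 3,4,5-trimethoxybenzyne, freed from its ortho-silyl triflate 5, accepts the hindered GH phenoxide at F2 and an iodine atom at F1. Its precursors are triflate 5 and diaryl ether phenol 10. Rings B and D are built by known copper-catalysed etherification of 3,4,5-trimethoxyphenol and iodination; further copper couplings and Baeyer–Villiger unmasking of formyl groups assemble the chain, and BBr3 frees the phenols.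

Key step: step 5

Remark: rings are lettered A to H from the 3,5-dihydroxyphenoxy end; in rings B, D and F position 1 bears the oxygen toward ring A and position 2 the oxygen toward ring H, in rings C, E and G these are positions 1 and 4; the target has no stereocentre, compounds 1, 6, 7, 14 and 17 are taken as catalogue chemicals, and all electron-rich phenols are handled under argon.

Step 1
Reactants: 1 3,4,5-trimethoxyphenol
Product: 2 2-bromo-3,4,5-trimethoxyphenol
Conditions: NBS (1.0 equiv), CH2Cl2, −78 → 0 °C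
Reagents that add atoms: N-bromosuccinimide, O=C1CCC(=O)N1Br
Why: Electrophilic aromatic bromination: the hydroxyl activates its two equivalent ortho positions (the para position carries a methoxy group), so one equivalent of NBS at low temperature should give a single monobromide.

Step 2
Reactants: 2 2-bromo-3,4,5-trimethoxyphenol
Product: 5 3,4,5-trimethoxy-2-(trimethylsilyl)phenyl trifluoromethanesulfonate, via aryl trimethylsilyl ether 3 (not isolated), via lithium silylphenoxide 4 (not isolated)
Conditions: HMDS, THF, 65 °C, then evaporate; n-BuLi, THF, −78 °C; Tf2O, −78 °C → rt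
Reagents that add atoms: hexamethyldisilazane, C[Si](C)(C)N[Si](C)(C)C; trifluoromethanesulfonic anhydride, O=S(=O)(OS(=O)(=O)C(F)(F)F)C(F)(F)F
Why: O-silylation followed by bromine–lithium exchange triggers the 1,3-shift of silicon from oxygen to carbon (retro-Brook rearrangement), driven by formation of the lithium phenoxide, which Tf2O then sulfonylates in the standard one-flask route to ortho-silylaryl triflates.

Step 3
Reactants: 6 2,4,6-trimethoxyphenol; 7 4-fluoro-2,6-dimethoxybenzaldehyde
Product: 8 2,6-dimethoxy-4-(2,4,6-trimethoxyphenoxy)benzaldehyde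
Conditions: Cs2CO3, DMSO, 90 °C, argon
Reagents that add atoms: none
Why: Nucleophilic aromatic substitution (addition–elimination): fluoride para to the formyl group is displaced through a Meisenheimer anion stabilised by the aldehyde, the two methoxy groups sit meta to the reacting carbon and do not deactivate it, and this pathway is little affected by the two ortho substituents of the phenoxide.

Step 4
Reactants: 8 2,6-dimethoxy-4-(2,4,6-trimethoxyphenoxy)benzaldehyde
Product: 10 2,6-dimethoxy-4-(2,4,6-trimethoxyphenoxy)phenol (GH phenol), via aryl formate 9 (not isolated)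
Conditions: mCPBA, NaHCO3, CH2Cl2, 0 °C; aq. Na2S2O3 wash; then K2CO3, MeOH, rt
Reagents that add atoms: 3-chloroperoxybenzoic acid, OOC(=O)c1cccc(Cl)c1
Why: Baeyer–Villiger oxidation in its Dakin form: the aryl group, made electron-rich by two ortho methoxy groups and the para aryloxy group, migrates in preference to hydrogen to give the formate, which mild methanolysis cleaves to the phenol.

Step 5
Reactants: 10 2,6-dimethoxy-4-(2,4,6-trimethoxyphenoxy)phenol (GH phenol); 5 3,4,5-trimethoxy-2-(trimethylsilyl)phenyl trifluoromethanesulfonate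
Product: 13 1-[2,6-dimethoxy-4-(2,4,6-trimethoxyphenoxy)phenoxy]-2-iodo-3,4,5-trimethoxybenzene (FGH iodide), via potassium phenoxide 11 (not isolated), via 3,4,5-trimethoxybenzyne 12 (not isolated)
Conditions: KH (1.0 equiv), 18-crown-6, THF, 0 °C; then KF, n-C4F9I (excess), slow addition of 5, THF, 0 °C → rt, dark
Reagents that add atoms: nonafluoro-1-iodobutane, FC(F)(F)C(F)(F)C(F)(F)C(F)(F)I
Why: Proposed new method: fluoride removes the silyl group of 5 and triflate departs to give aryne 12, whose triple bond is distorted by the neighbouring F6 methoxy group so that the remote carbon F2 is the flatter and more electrophilic one; phenoxide 11 adds there to form the F2–O bond, and the resulting aryl anion at F1, held between two oxygen-bearing carbons, attacks the iodine of C4F9I to form the F1–I bond, the expelled perfluorobutyl anion losing fluoride that carries the chain. The closest known reactions are the fluoride-induced O-arylation of phenols by arynes and three-component aryne couplings in which an amine or a thiolate adds and a halogen donor traps the aryl anion; the pairing of an aryloxide with an iodine donor has not been shown. No ring is closed and no stereocentre is formed. The step needs regioselectivity (oxygen at F2 and iodine at F1), secured by the F6 methoxy group that flanks the triple bond, and selectivity for iodine transfer over protonation, secured by a proton-free medium (phenoxide made with KH so that hydrogen is the only by-product, THF in place of nitrile solvents, excess iodine donor); both ortho positions and the para position of the phenoxide are substituted, so it can be neither C-arylated nor iodinated, and exclusion of light suppresses electron transfer to the iodide.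

Step 6
Reactants: 1 3,4,5-trimethoxyphenol; 14 4-bromo-3,5-dimethoxybenzaldehyde
Product: 15 3,5-dimethoxy-4-(3,4,5-trimethoxyphenoxy)benzaldehyde
Conditions: CuI (cat.), picolinic acid, K3PO4, DMSO, 100 °C, argon
Reagents that add atoms: none
Why: Ullmann-type diaryl ether synthesis catalysed by monovalent copper with picolinic acid, a system suited to hindered partners: the unhindered, electron-rich phenoxide of 1 displaces bromide at the carbon flanked by two methoxy groups, the para formyl group easing insertion of copper into the carbon–bromine bond, and the non-enolisable aldehyde is inert to K3PO4.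

Step 7
Reactants: 15 3,5-dimethoxy-4-(3,4,5-trimethoxyphenoxy)benzaldehyde
Product: 16 4-(2-iodo-3,4,5-trimethoxyphenoxy)-3,5-dimethoxybenzaldehyde
Conditions: NIS (1.05 equiv), TFA (cat.), MeCN, 0 °C → rt, dark
Reagents that add atoms: N-iodosuccinimide, O=C1CCC(=O)N1I
Why: Electrophilic aromatic iodination: the tetraoxygenated ring is far more nucleophilic than the formyl-deactivated ring, its two open positions are equivalent, and the first iodine slows a second substitution, so one monoiodide is expected.

Step 8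
Reactants: 16 4-(2-iodo-3,4,5-trimethoxyphenoxy)-3,5-dimethoxybenzaldehyde; 17 3,5-dimethoxyphenol
Product: 18 4-[2-(3,5-dimethoxyphenoxy)-3,4,5-trimethoxyphenoxy]-3,5-dimethoxybenzaldehyde (ABC aldehyde)
Conditions: CuI (cat.), picolinic acid, K3PO4, DMSO, 90 °C, argon
Reagents that add atoms: none
Why: Ullmann-type diaryl ether synthesis as in step 6: the unhindered, electron-rich phenoxide of 17 displaces iodide at the di-ortho-substituted carbon, and the aldehyde is inert to the non-nucleophilic base.

Step 9
Reactants: 18 4-[2-(3,5-dimethoxyphenoxy)-3,4,5-trimethoxyphenoxy]-3,5-dimethoxybenzaldehyde (ABC aldehyde)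
Product: 20 4-[2-(3,5-dimethoxyphenoxy)-3,4,5-trimethoxyphenoxy]-3,5-dimethoxyphenol (ABC phenol), via aryl formate 19 (not isolated)
Conditions: mCPBA, NaHCO3, CH2Cl2, 0 °C → rt; aq. Na2S2O3 wash; then K2CO3, MeOH, rt
Reagents that add atoms: 3-chloroperoxybenzoic acid, OOC(=O)c1cccc(Cl)c1
Why: Baeyer–Villiger (Dakin-type) oxidation as for 3,4,5-trialkoxybenzaldehydes: the para aryloxy oxygen favours aryl migration and the formate is methanolysed, so the formyl group serves as a masked C4 phenol that passed the copper step without protection.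

Step 10
Reactants: 20 4-[2-(3,5-dimethoxyphenoxy)-3,4,5-trimethoxyphenoxy]-3,5-dimethoxyphenol (ABC phenol); 16 4-(2-iodo-3,4,5-trimethoxyphenoxy)-3,5-dimethoxybenzaldehyde
Product: 21 4-[2-(4-{2-(3,5-dimethoxyphenoxy)-3,4,5-trimethoxyphenoxy}-3,5-dimethoxyphenoxy)-3,4,5-trimethoxyphenoxy]-3,5-dimethoxybenzaldehyde (ABCDE aldehyde)
Conditions: CuI (cat.), picolinic acid, K3PO4, DMSO, 90 °C, argon; 16 in excess
Reagents that add atoms: none
Why: The same Ullmann-type ether synthesis as in step 8, now between the unhindered C4 phenoxide of 20 and an excess of the readily made iodide 16.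

Step 11
Reactants: 21 ABCDE aldehyde
Product: 23 4-[2-(4-{2-(3,5-dimethoxyphenoxy)-3,4,5-trimethoxyphenoxy}-3,5-dimethoxyphenoxy)-3,4,5-trimethoxyphenoxy]-3,5-dimethoxyphenol (ABCDE phenol with free E4 hydroxyl), via aryl formate 22 (not isolated)
Conditions: mCPBA, NaHCO3, CH2Cl2, 0 °C → rt; aq. Na2S2O3 wash; then K2CO3, MeOH, rt
Reagents that add atoms: 3-chloroperoxybenzoic acid, OOC(=O)c1cccc(Cl)c1
Why: The same Baeyer–Villiger unmasking as in step 9; the aldehyde is the only function that the peracid should oxidise at this temperature, all other oxygens being methyl or aryl ethers.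

Step 12
Reactants: 23 ABCDE phenol; 13 FGH iodide
Product: 24 eicosa-O-methyl ether of the target (all twenty hydroxyls as methoxy groups)
Conditions: CuI, picolinic acid, K3PO4, DMSO, 100 °C, argon
Reagents that add atoms: none
Why: Ullmann-type diaryl ether synthesis joining the unhindered E4 phenoxide to the di-ortho-substituted carbon F1, the same pairing of partner types as in steps 8 and 10.

Step 13
Reactants: 24 eicosa-O-methyl ether of the target
Product: 25 target octamer CNP0319661.0
Conditions: BBr3 (large excess), CH2Cl2, −78 °C → rt; then H2O, 0 °C; reversed-phase isolation under argon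
Reagents that add atoms: none
Why: Lewis-acid cleavage of aryl methyl ethers (BBr3 demethylation): each methoxy oxygen is complexed by boron and its methyl group is removed by bromide in an SN2 step, the diaryl ether bonds offer no alkyl carbon for attack and should remain, and hydrolysis of the aryl borates should release the twenty hydroxyls.

Compound list
1 | 3,4,5-trimethoxyphenol | COc1cc(O)cc(OC)c1OC | starting material
2 | 2-bromo-3,4,5-trimethoxyphenol | Oc1cc(OC)c(OC)c(OC)c1Br | intermediate
3 | (2-bromo-3,4,5-trimethoxyphenoxy)trimethylsilane | C[Si](C)(C)Oc1cc(OC)c(OC)c(OC)c1Br | intermediate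
4 | lithium 3,4,5-trimethoxy-2-(trimethylsilyl)phenoxide | [Li+].[O-]c1cc(OC)c(OC)c(OC)c1[Si](C)(C)C | intermediate
5 | 3,4,5-trimethoxy-2-(trimethylsilyl)phenyl trifluoromethanesulfonate | COc1cc(OS(=O)(=O)C(F)(F)F)c([Si](C)(C)C)c(OC)c1OC | intermediate
6 | 2,4,6-trimethoxyphenol | COc1cc(OC)c(O)c(OC)c1 | starting material
7 | 4-fluoro-2,6-dimethoxybenzaldehyde | COc1cc(F)cc(OC)c1C=O | starting material
8 | 2,6-dimethoxy-4-(2,4,6-trimethoxyphenoxy)benzaldehyde | COc1cc(OC)c(Oc2cc(OC)c(C=O)c(OC)c2)c(OC)c1 | intermediate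
9 | 2,6-dimethoxy-4-(2,4,6-trimethoxyphenoxy)phenyl formate | COc1cc(OC)c(Oc2cc(OC)c(OC=O)c(OC)c2)c(OC)c1 | intermediate
10 | 2,6-dimethoxy-4-(2,4,6-trimethoxyphenoxy)phenol (GH phenol) | Oc1c(OC)cc(Oc2c(OC)cc(OC)cc2OC)cc1OC | intermediate
11 | potassium 2,6-dimethoxy-4-(2,4,6-trimethoxyphenoxy)phenoxide | [K+].[O-]c1c(OC)cc(Oc2c(OC)cc(OC)cc2OC)cc1OC | intermediate
12 | 3,4,5-trimethoxybenzyne (3,4,5-trimethoxy-1,2-didehydrobenzene) | COC1=C(OC)C(OC)=CC#C1 | intermediate
13 | 1-[2,6-dimethoxy-4-(2,4,6-trimethoxyphenoxy)phenoxy]-2-iodo-3,4,5-trimethoxybenzene (FGH iodide) | COc1cc(Oc2c(OC)cc(Oc3c(OC)cc(OC)cc3OC)cc2OC)c(I)c(OC)c1OC | intermediate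
14 | 4-bromo-3,5-dimethoxybenzaldehyde | COc1cc(C=O)cc(OC)c1Br | starting material
15 | 3,5-dimethoxy-4-(3,4,5-trimethoxyphenoxy)benzaldehyde | COc1cc(C=O)cc(OC)c1Oc1cc(OC)c(OC)c(OC)c1 | intermediate
16 | 4-(2-iodo-3,4,5-trimethoxyphenoxy)-3,5-dimethoxybenzaldehyde | COc1cc(C=O)cc(OC)c1Oc1cc(OC)c(OC)c(OC)c1I | intermediate
17 | 3,5-dimethoxyphenol | COc1cc(O)cc(OC)c1 | starting material
18 | 4-[2-(3,5-dimethoxyphenoxy)-3,4,5-trimethoxyphenoxy]-3,5-dimethoxybenzaldehyde (ABC aldehyde) | COc1cc(OC)cc(Oc2c(Oc3c(OC)cc(C=O)cc3OC)cc(OC)c(OC)c2OC)c1 | intermediate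
19 | 4-[2-(3,5-dimethoxyphenoxy)-3,4,5-trimethoxyphenoxy]-3,5-dimethoxyphenyl formate | COc1cc(OC)cc(Oc2c(Oc3c(OC)cc(OC=O)cc3OC)cc(OC)c(OC)c2OC)c1 | intermediate
20 | 4-[2-(3,5-dimethoxyphenoxy)-3,4,5-trimethoxyphenoxy]-3,5-dimethoxyphenol (ABC phenol) | COc1cc(OC)cc(Oc2c(Oc3c(OC)cc(O)cc3OC)cc(OC)c(OC)c2OC)c1 | intermediate
21 | ABCDE aldehyde: 4-[2-(4-{2-(3,5-dimethoxyphenoxy)-3,4,5-trimethoxyphenoxy}-3,5-dimethoxyphenoxy)-3,4,5-trimethoxyphenoxy]-3,5-dimethoxybenzaldehyde | COc1cc(OC)cc(Oc2c(Oc3c(OC)cc(Oc4c(Oc5c(OC)cc(C=O)cc5OC)cc(OC)c(OC)c4OC)cc3OC)cc(OC)c(OC)c2OC)c1 | intermediate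
22 | ABCDE formate: the aryl formate of phenol 23 | COc1cc(OC)cc(Oc2c(Oc3c(OC)cc(Oc4c(Oc5c(OC)cc(OC=O)cc5OC)cc(OC)c(OC)c4OC)cc3OC)cc(OC)c(OC)c2OC)c1 | intermediate
23 | ABCDE phenol: 4-[2-(4-{2-(3,5-dimethoxyphenoxy)-3,4,5-trimethoxyphenoxy}-3,5-dimethoxyphenoxy)-3,4,5-trimethoxyphenoxy]-3,5-dimethoxyphenol | COc1cc(OC)cc(Oc2c(Oc3c(OC)cc(Oc4c(Oc5c(OC)cc(O)cc5OC)cc(OC)c(OC)c4OC)cc3OC)cc(OC)c(OC)c2OC)c1 | intermediate
24 | eicosa-O-methyl ether of the target (ABCDEFGH octamer with twenty methoxy groups) | COc1cc(OC)cc(Oc2c(Oc3c(OC)cc(Oc4c(Oc5c(OC)cc(Oc6c(Oc7c(OC)cc(Oc8c(OC)cc(OC)cc8OC)cc7OC)cc(OC)c(OC)c6OC)cc5OC)cc(OC)c(OC)c4OC)cc3OC)cc(OC)c(OC)c2OC)c1 | intermediate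
25 | CNP0319661.0, the free eicosahydroxy octamer | Oc1cc(O)cc(Oc2c(Oc3c(O)cc(Oc4c(Oc5c(O)cc(Oc6c(Oc7c(O)cc(Oc8c(O)cc(O)cc8O)cc7O)cc(O)c(O)c6O)cc5O)cc(O)c(O)c4O)cc3O)cc(O)c(O)c2O)c1 | target

Total step count: 13. Longest linear sequence: 8 steps (6, 7, 8, 9, 10, 11, 12, 13).

Steps most likely to fail (the labels F1 to F8 below denote fallback compounds, not ring positions)

Step 5. The aryl anion may be protonated before it meets the iodine donor, or the very electron-rich phenoxide may transfer an electron to the perfluoroalkyl iodide, so that ether formation without iodination or oxidative loss of the phenol takes over. The fallback uses known chemistry only, sets out from 10 and comes back at 13. Purchasable 5-fluoro-1,2,3-trimethoxybenzene would be nitrated (Cu(NO3)2·3H2O, Ac2O, 0 °C) at one of its two equivalent open positions to give 5-fluoro-1,2,3-trimethoxy-4-nitrobenzene F1. Phenol 10 would then displace the fluoride ortho to the nitro group (Cs2CO3, DMF, 70 °C) to give 1-[2,6-dimethoxy-4-(2,4,6-trimethoxyphenoxy)phenoxy]-3,4,5-trimethoxy-2-nitrobenzene F2. Hydrogenation (H2, Pd/C, EtOAc) would give 6-[2,6-dimethoxy-4-(2,4,6-trimethoxyphenoxy)phenoxy]-2,3,4-trimethoxyaniline F3. Diazotisation with iodide capture (NaNO2, TsOH·H2O, KI, MeCN–H2O, 10 °C → rt) would pass through the arenediazonium 4-methylbenzenesulfonate F4 to iodide 13. The nitro group thus fixes the oxygen and iodine positions that the aryne step was meant to set.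

Step 12. Oxidative addition at the di-ortho-substituted carbon–iodine bond may be so slow that hydrodeiodination of the iodide and oxidation of the phenoxide win, and neither large fragment can be used in excess. The fallback moves the last union to the G4–O–H1 bond, where the electrophile is a cheap monomer; it sets out from 23 and 16 and comes back at 24. Phenol 23 would be coupled with an excess of iodide 16 under the conditions of step 10 to give the ABCDEFG heptamer aldehyde F5, with its formyl group at G4. Baeyer–Villiger oxidation as in step 11 would lead through the heptamer aryl formate F6 to the ABCDEFG heptamer phenol F7. Copper-catalysed coupling of this phenol with a large excess of commercial 2-iodo-1,3,5-trimethoxybenzene (CuI, picolinic acid, K3PO4, DMSO, 100 °C) would install ring H and give 24. Ring F then comes from 16, so 13 is not used on this path.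

Step 13. Ether cleavage may stop short at some of the twenty methoxy groups while the pyrogallol-type rings B, D and F oxidise in air on work-up, which would leave a mixture that cannot be purified as free phenols. The fallback isolates the target through a stable derivative; it sets out from 24 and comes back at 25. After BBr3 treatment and quench as in step 13, the crude polyphenol would be acetylated at once (Ac2O, pyridine, DMAP, rt) to the eicosaacetate F8, which is air-stable and separable on silica from under-demethylated material. Degassed HCl in MeOH (rt, then evaporation) would release 25 with only volatile by-products.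

Further compounds
F1 | step 5 | 5-fluoro-1,2,3-trimethoxy-4-nitrobenzene | COc1cc(F)c([N+](=O)[O-])c(OC)c1OC
F2 | step 5 | 1-[2,6-dimethoxy-4-(2,4,6-trimethoxyphenoxy)phenoxy]-3,4,5-trimethoxy-2-nitrobenzene | COc1cc(Oc2c(OC)cc(Oc3c(OC)cc(OC)cc3OC)cc2OC)c([N+](=O)[O-])c(OC)c1OC
F3 | step 5 | 6-[2,6-dimethoxy-4-(2,4,6-trimethoxyphenoxy)phenoxy]-2,3,4-trimethoxyaniline | COc1cc(Oc2c(OC)cc(Oc3c(OC)cc(OC)cc3OC)cc2OC)c(N)c(OC)c1OC
F4 | step 5 | 6-[2,6-dimethoxy-4-(2,4,6-trimethoxyphenoxy)phenoxy]-2,3,4-trimethoxybenzenediazonium 4-methylbenzenesulfonate | COc1cc(Oc2c(OC)cc(Oc3c(OC)cc(OC)cc3OC)cc2OC)c([N+]#N)c(OC)c1OC.Cc1ccc(S(=O)(=O)[O-])cc1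
F5 | step 12 | ABCDEFG heptamer aldehyde (phenol 23 O-arylated at E4 by ring F of 16, formyl group at G4) | COc1cc(OC)cc(Oc2c(Oc3c(OC)cc(Oc4c(Oc5c(OC)cc(Oc6c(Oc7c(OC)cc(C=O)cc7OC)cc(OC)c(OC)c6OC)cc5OC)cc(OC)c(OC)c4OC)cc3OC)cc(OC)c(OC)c2OC)c1
F6 | step 12 | ABCDEFG heptamer aryl formate | COc1cc(OC)cc(Oc2c(Oc3c(OC)cc(Oc4c(Oc5c(OC)cc(Oc6c(Oc7c(OC)cc(OC=O)cc7OC)cc(OC)c(OC)c6OC)cc5OC)cc(OC)c(OC)c4OC)cc3OC)cc(OC)c(OC)c2OC)c1
F7 | step 12 | ABCDEFG heptamer phenol with free G4 hydroxyl | COc1cc(OC)cc(Oc2c(Oc3c(OC)cc(Oc4c(Oc5c(OC)cc(Oc6c(Oc7c(OC)cc(O)cc7OC)cc(OC)c(OC)c6OC)cc5OC)cc(OC)c(OC)c4OC)cc3OC)cc(OC)c(OC)c2OC)c1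
F8 | step 13 | eicosaacetate of the target | CC(=O)Oc1cc(OC(C)=O)cc(Oc2c(Oc3c(OC(C)=O)cc(Oc4c(Oc5c(OC(C)=O)cc(Oc6c(Oc7c(OC(C)=O)cc(Oc8c(OC(C)=O)cc(OC(C)=O)cc8OC(C)=O)cc7OC(C)=O)cc(OC(C)=O)c(OC(C)=O)c6OC(C)=O)cc5OC(C)=O)cc(OC(C)=O)c(OC(C)=O)c4OC(C)=O)cc3OC(C)=O)cc(OC(C)=O)c(OC(C)=O)c2OC(C)=O)c1
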